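The readings are calculated on assumed constants; scatter was added.

Don't start from the rate constants: test first how much they matter in this flask.

in all of them: starting material 0.30 M
- blue: reagent 0.38 M; run made earlier
- flask: reagent 0.750 M; time 30 min

blue run (percent of the starting material charged)

| time / min | starting material / % | mono adduct / % |
|---|---|---|
| 0.250 | 57.1 | 25.1 |
| 0.500 | 35.4 | 34.4 |
| 1.33 | 14.7 | 38.0 |
| 3.00 | 8.8 | 32.7 |

(readings scatter by 1 percentage point)

* amount of starting material at 30 min, in percent of the starting material charged
* amount of mono adduct at 30 min, in percent of the starting material charged
* amount of double product at 30 min, in percent of the starting material charged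
* amount of tris adduct at 30 min, in percent of the starting material charged

- a reading or a percentage of tris adduct counts all its forms, free or not

Test each given number in turn, in powers of ten. Take the time first. The first blue reading, scaled to this flask's reagent, gives starting material a half-life of about 0.157 min. So 30 min lies 2.28 powers of ten beyond it, and a rate wrong by a factor of 2 shifts that by just 0.301.

Now take the charges. In this flask 2.50 is the reagent budget, the reagent charged per starting material charged. Double product holds 2 reagents and tris adduct 3, so reagent is the limiting reagent here.

Last, take the readings. At 3.00 min the blue run reads 8.8% starting material and 32.7% mono adduct on a budget of 1.27. Give all the rest two reagents each and the sum overshoots that budget. Half the excess is a silent share of about 11.5%. No reading shows it: it is inferred from this balance, as material taken to hold no reagent.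

Carry that share into this flask and let everything else end as double product or tris adduct. Tris adduct is then the budget minus twice the non-silent part, 73.0%.

The forecast says 0.5% starting material, 6% mono adduct, 60% double product and 33% tris adduct, since “it stays in excess for longer”, and my reckoning differs by putting tris adduct higher.

The flask gives 2.41% starting material, 8.17% mono adduct, 5.00% double product and 77.1% tris adduct, crystals counted.

    starting material + reagent → mono adduct (k = 0.0740 L mol⁻¹ s⁻¹)
    reagent + mono adduct → double product (k = 0.0360 L mol⁻¹ s⁻¹)
    reagent + double product → tris adduct (k = 0.0760 L mol⁻¹ s⁻¹)
    crystals ⇌ tris adduct, rate k4*(cs4 - [tris adduct]) while solid is left; crystals form when [tris adduct] > cs4 (solubility = 0.200 M, k = 0.0290 s⁻¹)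
    starting material ⇌ dormant form (K = 3.00, k = 0.0130 s⁻¹)

Count the reagent held in this flask: mono adduct once, double product twice, tris adduct 3 times. That makes 2.49 per starting material, on a budget of 2.50, with 0.17% of the reagent left. Now charge a neighbouring flask with 1.3 M reagent. Its budget is 4.33, above the 3 that tris adduct holds, so the reckoning leaves 30.7% of its reagent over. That neighbouring flask ends with 31% of its reagent left and 99.9% tris adduct.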